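## Structural features

The target is a linear chain of six benzene rings, A to F, joined only by five diaryl ether oxygens. It carries fifteen free phenolic hydroxyls and has no stereocenter, so nothing stereochemical has to be set or preserved. Rings A, B, C and E are 1,2,3,5-tetraoxygenated (a phloroglucinol pattern plus one more oxygen). Ring F is a 3,4,5-trihydroxyphenoxy unit. Ring D is pentaoxygenated: aryloxy groups on the neighbouring carbons C1 and C6, hydroxyls on C3, C4 and C5, and one hydrogen at C2. Each ether oxygen joins a carbon flanked by two oxygen-bearing carbons (C1 of A, C4 of B, C and E, C6 of D) to a more open carbon of the next ring, so every link is a crowded, electron-rich diaryl ether. The free polyphenol, and above all the two pyrogallol-type rings D and F, should oxidise readily in air, especially under base; the hydroxyls therefore stay masked until the last step. The real difficulty is regiochemical: twenty oxygen atoms must be placed correctly, five hindered C–O bonds must be made, and chemically similar ring C–H positions must be told apart. The key step uses the fact that C4–H of ring D and C4–H of ring F each lie between two oxygen-bearing carbons (C3 and C5) that can carry methoxymethyl ethers. Without these two oxygens, rings D and F become simple resorcinol-type units.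

## Logic of the disconnections

**25 to 24.** The eleven O–CH3 bonds and four O–CH2OCH3 bonds are cut. The fifteen phenols are thereby masked until the end, and every earlier intermediate is a neutral ether that can be chromatographed. The forward step must cleave all fifteen ethers in one Lewis-acid operation, leave the five diaryl ether bonds intact, and be worked up without oxygen.

**24 to 22 and 23.** The bond between C1 of ring A and the ether oxygen is cut, with the oxygen left on ring B. Ring A has two C–H groups, each between two methoxy groups, that would be metalated in the key step, so it has to arrive after it. This reduces the hexamer to a pentamer phenol and the stock arene 23. The forward coupling must form a C–O bond at a carbon flanked by two methoxy groups; the phenol partner is unhindered.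

**22 to 21 to 20.** The O–Si bond on ring B and the two new O–CH3 bonds at C4 of rings D and F are cut. Three phenolic oxygens must be distinguished, so the two new hydroxyls are capped first and the ring B oxygen is then released alone. The methylation must not disturb the silyl ether, and the fluoride step must leave the acetals untouched.

**20 to 17 (key).** The C4–O bonds of rings D and F are cut. These two oxygens are the only departures from a phloroglucinol-derived pattern; without them both rings come from 1. Both oxygens are then introduced in a single operation. The forward step needs twofold deprotonation only at the C–H between two methoxymethyl ethers. For that reason every other C–H in 17 has at most one coordinating neighbour, and ring B ends in a bulky silyl ether.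

**17 to 11 and 16.** The bond between C1 of ring E and the oxygen on C6 of ring D is cut. This central cut divides the pentamer into a trimer phenol and a dimer bromide and keeps the reliable polarity of hindered phenoxide plus bromide on an open carbon. The forward coupling must engage a phenoxide flanked by two oxygenated carbons, and it is the only copper coupling the silyl ether has to survive.

**16 to 15 and 5; 15 to 12 to 1.** The bond between C1 of ring F and the oxygen on C4 of ring E is cut. Because 5 holds both a phenol and a bromide, ring F is joined by an oxidative boronic acid coupling that ignores C–Br bonds, and 5 needs no protecting group. The demand is conversion of C–Br into C–B without deprotonation between the two acetal groups.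

**11 to 10 to 8.** The O–Si bond is cut, and the phenolic C–O bonds at C1 of ring B and C6 of ring D are traced back to C–CHO bonds. The formyl groups act as masked phenols: the one on ring D activates its bromide for coupling, and the one on ring B is inert in the couplings. Both phenols appear in one oxidation and differ in their steric surroundings. The forward steps need aryl migration in both Baeyer–Villiger events and silylation only at the open ring B hydroxyl.

**8 to 6 and 7; 6 to 4 and 5; 4 to 3 to 1.** The B(C4)O–C(C1) and C(C4)O–D(C1) bonds are cut, each as hindered phenoxide plus aryl bromide. The bromide of 4 lies ortho to a formyl group and should react before the bromide of 5, so 5 can be used unprotected. The route then rests on three stock phenols, 1, 5 and 7. The demands are a chemoselective first coupling and formylation of 1 next to bromine.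

## Other disconnections considered

**Alternative 1:** Ring D is taken apart into the four ring carbons of dimethyl squarate A3 and the two alkyne carbons of the aryl ynol ether A4 of the ABC trimer. In the forward direction lithiated A4 adds to A3 to give the 4-alkynyl-4-hydroxycyclobutenone A2. Heating would open the four-membered ring to an enynyl ketene, and closure between the ketene carbon and the aryloxy-bearing alkyne carbon, followed by hydrogen transfer, would give the quinone A1.
- In its favour: all five oxygenated carbons of ring D arrive with their oxygens, so no C–H selectivity question arises for ring D. The ring-forming step is a neutral thermolysis without reagents. On this point the alternative is better than the chosen plan.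
- Against it: an aryloxy group on the alkyne terminus stabilises a radical and is expected to favour the competing five-membered closure to an alkylidene cyclopentenedione. After reduction of A1, ring E must be attached to the more hindered hydroquinone hydroxyl (the one next to the aryloxy group), which needs a protection sequence. The extra oxygen of ring F is not addressed, and A4 must be made from a 2,6-dimethoxyphenol in further steps.
- Comparison: on structure it fixes ring D by construction but does not help with ring F or the ether bonds. On mechanism it is a pericyclic cascade with a regiochemical branch, against a coordination-directed deprotonation whose site is predictable. On step economy, ring D would cost about five or six operations against three building-block steps plus a share of one hydroxylation. Both plans end with the same exhaustive demethylation, so they are equal there.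

**Alternative 2:** The C1–C6 bond of ring A is cut, opening it to the triketide ester A6, a methyl 6-aryloxy-3,5-dioxohexanoate carrying the methylated BCDEF pentamer on oxygen. In the forward direction the polyanion of A6 would cyclise by attack of the aryloxymethyl carbanion on the ester carbonyl (Claisen type), and enolisation would give the hexamer A5 with ring A as a free triol.
- In its favour: the A–O–B link comes from O-alkylation of an unhindered phenol, not from coupling at a carbon between two methoxy groups. That is better than step 14 of the chosen plan. Ring A also needs no demethylation, and the closure follows the polyketide origin of phloroglucinol.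
- Against it: lactonisation to a 4-hydroxy-2-pyranone competes. The nucleophile must form at the least acidic site, only after the two doubly activated methylenes are deprotonated. A5 still carries twelve methyl ethers, which would have to be cleaved in the presence of a free phloroglucinol ring. The pyrogallol oxygens of rings D and F are not addressed at all.
- Comparison: on structure it solves only the last ring and still needs a pentamer phenol like 22 from a route like the chosen one. On mechanism it is enolate acylation against copper coupling. On step economy it needs about three operations (O-alkylation, chain extension, cyclisation) where the chosen plan needs one.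

**Alternative 3:** The C1–C2 and C1–C6 bonds of ring E are cut. C1 comes from the ylide carbon of the aryloxymethyl phosphonium salt A8 of the ABCD tetramer, and the other five ring atoms come from the pyranone A9. In the forward direction A9 is O-silylated to the 4-silyloxypyrylium salt A10. The ylide from A8 would add at C2, the 2H-pyran would open to a dienal, and intramolecular Wittig closure would give the pentamer A7.
- In its favour: the most congested ether bond, D–O–E, is never made by cross-coupling, because its oxygen is already on ring D. That is better than step 10 of the chosen plan. Ring E arrives with its C4 oxygen as a silyl ether, ready for the E–F coupling, and the symmetry of A10 removes any regiochemical question. On differentiation of the ring E oxygen it is the equal of the chosen plan.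
- Against it: A9 is not a stock compound in this substitution pattern. A10 is a moisture-sensitive, strongly electrophilic species, and an oxygen-substituted ylide could attack silicon or C4. Preparing A8 from a phenol flanked by aryloxy and methoxy groups adds steps. A8 already contains ring D fully oxygenated, so the C4 oxygen of ring D must be introduced earlier anyway, and ring F must still be coupled on afterwards.
- Comparison: on structure it solves one of five ether bonds. On mechanism it is polar addition, electrocyclic opening and olefination against copper-mediated C–O coupling. On step economy it needs about four operations for what step 10 does in one. The final demethylation is the same in both.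

Key step: step 11

Remark on the chemistry: ring D needs its two aryloxy groups on adjacent carbons and its acetal oxygens ortho and para to one of them. A unit derived from 2,4-dihydroxybenzaldehyde cannot supply this pattern, so ring D is made from 5-bromobenzene-1,3-diol by formylation next to bromine, and 4-hydroxy-3,5-dimethoxybenzaldehyde serves as ring B.

Remark on the chemistry: the precursor and product of the key step are kept unchanged as 17 and 20; the silyl ether is introduced only at step 6, so that it passes through a single copper coupling.

## Route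

Step 1
Reactants: 1 5-bromobenzene-1,3-diol
Product: 3 2-bromo-4,6-dihydroxybenzaldehyde, via iminium chloride 2 (not isolated)
Conditions: POCl3, DMF, MeCN, 0 °C → rt; then H2O, 50 °C
Reagents that add atoms: N,N-dimethylformamide, CN(C)C=O; water, O
Why: Vilsmeier–Haack formylation; the chloroiminium ion should attack C4 of the resorcinol, para to one hydroxyl and ortho to the other, as resorcinol and 5-alkylresorcinols do, and hydrolysis of 2 releases the aldehyde with bromine where ring D later joins ring C.

Step 2
Reactants: 3 2-bromo-4,6-dihydroxybenzaldehyde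
Product: 4 2-bromo-4,6-bis(methoxymethoxy)benzaldehyde
Conditions: MOMCl, iPr2NEt, CH2Cl2, 0 → 40 °C
Reagents that add atoms: chloromethyl methyl ether, COCCl
Why: O-alkylation of both phenols to mixed acetals; warming with excess reagent should also alkylate the hydroxyl hydrogen-bonded to the formyl group.

Step 3
Reactants: 4 2-bromo-4,6-bis(methoxymethoxy)benzaldehyde; 5 4-bromo-2,6-dimethoxyphenol
Product: 6 2-(4-bromo-2,6-dimethoxyphenoxy)-4,6-bis(methoxymethoxy)benzaldehyde
Conditions: CuI (10 mol %), picolinic acid (20 mol %), K3PO4, DMSO, 80 °C; 4 in excess
Reagents that add atoms: none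
Why: Ullmann diaryl ether synthesis; the bromide ortho to the formyl group is activated, whereas the bromide of 5 lies para to the phenoxide oxygen and is deactivated, so cross-coupling should precede self-condensation.

Step 4
Reactants: 6 2-(4-bromo-2,6-dimethoxyphenoxy)-4,6-bis(methoxymethoxy)benzaldehyde; 7 4-hydroxy-3,5-dimethoxybenzaldehyde
Product: 8 4-{4-[2-formyl-3,5-bis(methoxymethoxy)phenoxy]-3,5-dimethoxyphenoxy}-3,5-dimethoxybenzaldehyde
Conditions: CuI (20 mol %), picolinic acid (40 mol %), K3PO4, DMSO, 100 °C
Reagents that add atoms: none
Why: Ullmann coupling of a 2,6-dimethoxyphenoxide with the only C–Br bond left; 7 has no halogen, so only the B–O–C bond can form, and the picolinate copper system is suited to ortho-disubstituted phenoxides.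

Step 5
Reactants: 8 BCD dialdehyde
Product: 10 4-{4-[2-hydroxy-3,5-bis(methoxymethoxy)phenoxy]-3,5-dimethoxyphenoxy}-3,5-dimethoxyphenol, via bis(formate) 9 (not isolated)
Conditions: mCPBA, CH2Cl2, 0 °C → rt; aq NaHCO3 wash; then K2CO3 (cat.), MeOH, 0 °C, argon
Reagents that add atoms: 3-chloroperoxybenzoic acid, O=C(OO)c1cccc(Cl)c1
Why: twofold Baeyer–Villiger (Dakin-type) oxidation; the oxygen-rich aryl groups should migrate in preference to hydrogen on both aldehydes, and mild methanolysis of the aryl formates 9 frees both phenols while the acetals remain.

Step 6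
Reactants: 10 BCD diphenol
Product: 11 2-{2,6-dimethoxy-4-[2,6-dimethoxy-4-(triisopropylsilyloxy)phenoxy]phenoxy}-4,6-bis(methoxymethoxy)phenol
Conditions: TIPSCl (1.05 equiv), imidazole, DMF, 0 °C
Reagents that add atoms: chlorotriisopropylsilane, CC(C)[Si](Cl)(C(C)C)C(C)C
Why: silylation under steric control; the bulky chlorosilane should react at the ring B hydroxyl between two C–H groups and not at the ring D hydroxyl, which is flanked by an aryloxy and an acetal oxygen.

Step 7
Reactants: 1 5-bromobenzene-1,3-diol
Product: 12 1-bromo-3,5-bis(methoxymethoxy)benzene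
Conditions: MOMCl, iPr2NEt, CH2Cl2, 0 °C → rt
Reagents that add atoms: chloromethyl methyl ether, COCCl
Why: standard acetal protection of both phenols, which also supplies the directing groups of ring F.

Step 8
Reactants: 12 1-bromo-3,5-bis(methoxymethoxy)benzene
Product: 15 [3,5-bis(methoxymethoxy)phenyl]boronic acid, via aryllithium 13 (not isolated), via lithium triisopropoxyborate 14 (not isolated)
Conditions: B(OiPr)3, n-BuLi, THF–toluene, −78 °C (in situ trap); aq NH4Cl
Reagents that add atoms: triisopropyl borate, CC(C)OB(OC(C)C)OC(C)C; water, O; n-butyllithium, [Li]CCCC (lithium of 13 and 14 only)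
Why: bromine–lithium exchange at −78 °C should be faster than ring deprotonation, and the borate present in the flask traps 13 before it can isomerise to the lithio species between the acetal groups; mild hydrolysis gives the boronic acid.

Step 9
Reactants: 15 [3,5-bis(methoxymethoxy)phenyl]boronic acid; 5 4-bromo-2,6-dimethoxyphenol
Product: 16 5-bromo-2-[3,5-bis(methoxymethoxy)phenoxy]-1,3-dimethoxybenzene
Conditions: Cu(OAc)2 (20 mol %), pyridine, 4 Å MS, CH2Cl2, O2 (1 atm), rt; 15 in excess
Reagents that add atoms: none
Why: Chan–Lam oxidative C–O coupling at room temperature; divalent copper does not insert into the C–Br bond of 5 under these conditions, so the E–O–F bond should form with the bromide kept for step 10.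

Step 10
Reactants: 11 BCD phenol with ring B triisopropylsilyl ether; 16 5-bromo-2-[3,5-bis(methoxymethoxy)phenoxy]-1,3-dimethoxybenzene
Product: 17 deoxy BCDEF pentamer (ring B O-triisopropylsilyl; rings B, C and E dimethyl ethers; rings D and F 3,5-bis(methoxymethyl) ethers with C4–H)
Conditions: CuI (20 mol %), N,N-dimethylglycine hydrochloride (60 mol %), Cs2CO3, 1,4-dioxane, 100 °C, argon; 16 in excess
Reagents that add atoms: none
Why: Ullmann coupling of the ring D phenoxide with the bromide on the open C1 of ring E; the amino acid ligand permits coupling in weakly polar dioxane, which should spare the aryl silyl ether in its only exposure to such conditions.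

Step 11
Reactants: 17 deoxy BCDEF pentamer
Product: 20 BCDEF pentamer with free hydroxyls at C4 of rings D and F, via dilithio pentamer 18 (not isolated), via bis(dimethoxyboryl) pentamer 19 (not isolated)
Conditions: n-BuLi (2.5 equiv), THF, −20 → 0 °C; B(OMe)3, −78 °C → rt; AcOH, 30% aq H2O2, 0 °C → rt
Reagents that add atoms: hydrogen peroxide, OO; n-butyllithium, [Li]CCCC (lithium of 18 only); trimethyl borate, COB(OC)OC (boryl groups of 19 only)
Why: The closest known reaction type is directed ortho-metalation of resorcinol bis(methoxymethyl) ethers followed by boration and peroxide oxidation. n-Butyllithium should bind to the acetal oxygens and remove the C–H held between two such groups, giving an aryllithium chelated from both sides. Only C4 of ring D and C4 of ring F have two methoxymethoxy neighbours, so 18 should form with both sites metalated. Every other ring C–H lies beside a diaryl ether oxygen, a methyl ether or the bulky silyl ether, none of which offers the same twofold coordination, and the amount of base is limited to hold this selectivity. Trimethyl borate traps both carbanions as boronates 19. Hydroperoxide then adds to boron, each aryl group shifts from boron to oxygen, and hydrolysis of the borate esters gives the two phenols. The acidic peroxide work-up is chosen so that the silyl ether and the acetals survive. No ring is closed and no stereocenter is formed.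

Step 12
Reactants: 20 BCDEF pentamer diol
Product: 21 BCDEF pentamer with methoxy groups at C4 of rings D and F
Conditions: MeI, K2CO3, acetone, 55 °C
Reagents that add atoms: iodomethane, CI
Why: Williamson O-methylation of the two new hindered phenols, so that they cannot compete in step 14; anhydrous acetone with carbonate should leave the aryl silyl ether intact.

Step 13
Reactants: 21 methylated BCDEF pentamer silyl ether
Product: 22 BCDEF pentamer phenol (free hydroxyl at C1 of ring B)
Conditions: TBAF, AcOH, THF, 0 °C
Reagents that add atoms: none
Why: fluoride cleavage of the Si–O bond, buffered with acetic acid so that the electron-rich phenoxide is not exposed to base and air; methyl ethers and acetals are inert to fluoride.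

Step 14
Reactants: 22 BCDEF pentamer phenol; 23 2-iodo-1,3,5-trimethoxybenzene
Product: 24 hexamer with eleven methyl ethers and four methoxymethyl ethers
Conditions: CuI (20 mol %), picolinic acid (40 mol %), K3PO4, DMSO, 100 °C; 23 in excess
Reagents that add atoms: none
Why: Ullmann coupling of an unhindered phenoxide with an ortho-disubstituted aryl iodide, the combination for which the picolinate copper system is suited; ring A enters only now, so its C–H groups between methoxy groups never meet the alkyllithium.

Step 15
Reactants: 24 protected hexamer
Product: 25 CNP0175585.0 (target, all fifteen hydroxyls free)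
Conditions: BBr3 (excess), CH2Cl2, −78 °C → rt, argon; then H2O, 0 °C
Reagents that add atoms: none
Why: Lewis-acid ether cleavage; boron binds each ether oxygen and bromide attacks the methyl or acetal carbon, while the diaryl ether bonds cannot be attacked at their sp2 carbons, and exclusion of oxygen protects the pyrogallol rings.

## Compound list

1 | 5-bromobenzene-1,3-diol | Oc1cc(O)cc(Br)c1 | starting material
2 | [(2-bromo-4,6-dihydroxyphenyl)methylidene]dimethylammonium chloride | C[N+](C)=Cc1c(O)cc(O)cc1Br.[Cl-] | intermediate (not isolated)
3 | 2-bromo-4,6-dihydroxybenzaldehyde | O=Cc1c(O)cc(O)cc1Br | intermediate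
4 | 2-bromo-4,6-bis(methoxymethoxy)benzaldehyde | COCOc1cc(Br)c(C=O)c(OCOC)c1 | intermediate
5 | 4-bromo-2,6-dimethoxyphenol | COc1cc(Br)cc(OC)c1O | starting material
6 | 2-(4-bromo-2,6-dimethoxyphenoxy)-4,6-bis(methoxymethoxy)benzaldehyde | COCOc1cc(OCOC)c(C=O)c(Oc2c(OC)cc(Br)cc2OC)c1 | intermediate
7 | 4-hydroxy-3,5-dimethoxybenzaldehyde | COc1cc(C=O)cc(OC)c1O | starting material
8 | 4-{4-[2-formyl-3,5-bis(methoxymethoxy)phenoxy]-3,5-dimethoxyphenoxy}-3,5-dimethoxybenzaldehyde | O=Cc1cc(OC)c(Oc2cc(OC)c(Oc3cc(OCOC)cc(OCOC)c3C=O)c(OC)c2)c(OC)c1 | intermediate
9 | bis(formate) of 10 (formyloxy groups at C1 of ring B and C6 of ring D) | O=COc1cc(OC)c(Oc2cc(OC)c(Oc3cc(OCOC)cc(OCOC)c3OC=O)c(OC)c2)c(OC)c1 | intermediate (not isolated)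
10 | 4-{4-[2-hydroxy-3,5-bis(methoxymethoxy)phenoxy]-3,5-dimethoxyphenoxy}-3,5-dimethoxyphenol | Oc1cc(OC)c(Oc2cc(OC)c(Oc3cc(OCOC)cc(OCOC)c3O)c(OC)c2)c(OC)c1 | intermediate
11 | 2-{2,6-dimethoxy-4-[2,6-dimethoxy-4-(triisopropylsilyloxy)phenoxy]phenoxy}-4,6-bis(methoxymethoxy)phenol | CC(C)[Si](C(C)C)(C(C)C)Oc1cc(OC)c(Oc2cc(OC)c(Oc3cc(OCOC)cc(OCOC)c3O)c(OC)c2)c(OC)c1 | intermediate
12 | 1-bromo-3,5-bis(methoxymethoxy)benzene | COCOc1cc(Br)cc(OCOC)c1 | intermediate
13 | 3,5-bis(methoxymethoxy)phenyllithium | [Li]c1cc(OCOC)cc(OCOC)c1 | intermediate (not isolated)
14 | lithium triisopropoxy[3,5-bis(methoxymethoxy)phenyl]borate | [Li+].CC(C)O[B-](OC(C)C)(OC(C)C)c1cc(OCOC)cc(OCOC)c1 | intermediate (not isolated)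
15 | [3,5-bis(methoxymethoxy)phenyl]boronic acid | OB(O)c1cc(OCOC)cc(OCOC)c1 | intermediate
16 | 5-bromo-2-[3,5-bis(methoxymethoxy)phenoxy]-1,3-dimethoxybenzene | COCOc1cc(OCOC)cc(Oc2c(OC)cc(Br)cc2OC)c1 | intermediate
17 | deoxy BCDEF pentamer: ring B O-triisopropylsilyl, rings B, C, E dimethyl ethers, rings D and F 3,5-bis(methoxymethyl) ethers | CC(C)[Si](C(C)C)(C(C)C)Oc1cc(OC)c(Oc2cc(OC)c(Oc3cc(OCOC)cc(OCOC)c3Oc3cc(OC)c(Oc4cc(OCOC)cc(OCOC)c4)c(OC)c3)c(OC)c2)c(OC)c1 | intermediate
18 | 17 lithiated at C4 of ring D and C4 of ring F | CC(C)[Si](C(C)C)(C(C)C)Oc1cc(OC)c(Oc2cc(OC)c(Oc3cc(OCOC)c([Li])c(OCOC)c3Oc3cc(OC)c(Oc4cc(OCOC)c([Li])c(OCOC)c4)c(OC)c3)c(OC)c2)c(OC)c1 | intermediate (not isolated)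
19 | 17 with dimethoxyboryl groups at C4 of ring D and C4 of ring F | CC(C)[Si](C(C)C)(C(C)C)Oc1cc(OC)c(Oc2cc(OC)c(Oc3cc(OCOC)c(B(OC)OC)c(OCOC)c3Oc3cc(OC)c(Oc4cc(OCOC)c(B(OC)OC)c(OCOC)c4)c(OC)c3)c(OC)c2)c(OC)c1 | intermediate (not isolated)
20 | BCDEF pentamer with free hydroxyls at C4 of rings D and F | CC(C)[Si](C(C)C)(C(C)C)Oc1cc(OC)c(Oc2cc(OC)c(Oc3cc(OCOC)c(O)c(OCOC)c3Oc3cc(OC)c(Oc4cc(OCOC)c(O)c(OCOC)c4)c(OC)c3)c(OC)c2)c(OC)c1 | intermediate
21 | BCDEF pentamer with methoxy groups at C4 of rings D and F, ring B O-triisopropylsilyl | CC(C)[Si](C(C)C)(C(C)C)Oc1cc(OC)c(Oc2cc(OC)c(Oc3cc(OCOC)c(OC)c(OCOC)c3Oc3cc(OC)c(Oc4cc(OCOC)c(OC)c(OCOC)c4)c(OC)c3)c(OC)c2)c(OC)c1 | intermediate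
22 | BCDEF pentamer phenol (free hydroxyl at C1 of ring B) | Oc1cc(OC)c(Oc2cc(OC)c(Oc3cc(OCOC)c(OC)c(OCOC)c3Oc3cc(OC)c(Oc4cc(OCOC)c(OC)c(OCOC)c4)c(OC)c3)c(OC)c2)c(OC)c1 | intermediate
23 | 2-iodo-1,3,5-trimethoxybenzene | COc1cc(OC)c(I)c(OC)c1 | starting material
24 | protected hexamer: eleven methyl ethers, methoxymethyl ethers at C3 and C5 of rings D and F | COc1cc(OC)c(Oc2cc(OC)c(Oc3cc(OC)c(Oc4cc(OCOC)c(OC)c(OCOC)c4Oc4cc(OC)c(Oc5cc(OCOC)c(OC)c(OCOC)c5)c(OC)c4)c(OC)c3)c(OC)c2)c(OC)c1 | intermediate
25 | CNP0175585.0 | Oc1cc(O)c(Oc2cc(O)c(Oc3cc(O)c(Oc4cc(O)c(O)c(O)c4Oc4cc(O)c(Oc5cc(O)c(O)c(O)c5)c(O)c4)c(O)c3)c(O)c2)c(O)c1 | target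

## Step count and risks

Total step count: 15. Longest linear sequence: 12 steps (steps 1 to 6 and 10 to 15); steps 7 to 9 form the side branch to 16.

**Step 11 (key step).** The likely failure is incomplete second metalation once the first aryllithium has formed and aggregated, together with deprotonation beside the diaryl ether oxygen at C2 or C6 of ring F or C2 of ring D. Either would leave mono-hydroxylated or wrongly hydroxylated material.
Fallback: the oxygen of ring F is brought in earlier, so that only one metalation remains at the pentamer stage. It sets out from 12. Lithiation with LDA (an amide base that leaves the C–Br bond alone) between the two acetal groups, boration with B(OMe)3 and peroxide oxidation give 4-bromo-2,6-bis(methoxymethoxy)phenol F1. O-methylation gives 5-bromo-2-methoxy-1,3-bis(methoxymethoxy)benzene F2. Bromine–lithium exchange with in situ borate trapping gives [4-methoxy-3,5-bis(methoxymethoxy)phenyl]boronic acid F3. Chan–Lam coupling with 5 gives 5-bromo-2-[4-methoxy-3,5-bis(methoxymethoxy)phenoxy]-1,3-dimethoxybenzene F4. Ullmann coupling with 11 gives the pentamer with ring F complete and ring D still deoxy, F5. A single directed lithiation, boration and oxidation at C4 of ring D gives the mono-phenol F6, and O-methylation returns to the route at 21.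

**Step 10.** The phenoxide of 11 sits between an aryloxy and an acetal oxygen, so C–O bond formation may be slow and hydrodebromination of 16 may win. The silyl ether may also be transferred or lost at 100 °C in the presence of carbonate.
Fallback: it sets out from 16. Bromine–lithium exchange with in situ borate trapping gives {4-[3,5-bis(methoxymethoxy)phenoxy]-3,5-dimethoxyphenyl}boronic acid F7. Chan–Lam coupling of F7 with 11 at room temperature (Cu(OAc)2, pyridine, O2) returns to the route at 17.

**Step 14.** Oxidative addition at a carbon flanked by two methoxy groups may be slow, and reductive loss of iodine from 23 may outpace coupling.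
Fallback: the polarity is reversed. It sets out from 22, which is converted with triflic anhydride and pyridine into the pentamer aryl triflate F8. Pd(OAc)2 with 2-(di-tert-butylphosphino)-2′,4′,6′-triisopropylbiphenyl, K3PO4 and toluene at 100 °C then couples F8 with 2,4,6-trimethoxyphenol, returning to the route at 24.

**Step 15.** Cleavage of fifteen ethers may stop short as borate complexes precipitate, and the pyrogallol rings may oxidise during work-up and chromatography.
Fallback: it sets out from 24. After the same BBr3 treatment the crude polyphenol is acetylated at once (Ac2O, pyridine) to the pentadecaacetate F9, which is stable and can be purified on silica. Acid methanolysis (HCl from acetyl chloride in MeOH, argon) returns to the route at 25.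

**Step 3.** Self-condensation through the bromide of 5, or further reaction of the bromide of product 6 with remaining phenoxide, would give oligomeric ethers.
Fallback: the phenol of ring C is protected and the order of bond formation is changed. It sets out from 5. Benzylation (BnBr, K2CO3) gives 2-(benzyloxy)-5-bromo-1,3-dimethoxybenzene F10. Ullmann coupling with 7 gives 4-[4-(benzyloxy)-3,5-dimethoxyphenoxy]-3,5-dimethoxybenzaldehyde F11. Hydrogenolysis (H2, Pd/C, EtOAc, stopped before the aldehyde is reduced) gives 4-(4-hydroxy-3,5-dimethoxyphenoxy)-3,5-dimethoxybenzaldehyde F12. Ullmann coupling of F12 with 4 returns to the route at 8.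

**Step 9.** Oxidative coupling of the 2,6-disubstituted phenol may be sluggish, so that protodeboronation and homocoupling of 15 consume the boronic acid.
Fallback: it sets out from 12. Copper-catalysed aromatic Finkelstein exchange (NaI, CuI, N,N′-dimethylethane-1,2-diamine, dioxane) gives 1-iodo-3,5-bis(methoxymethoxy)benzene F13. Ullmann coupling of F13 with 5 at 80 °C, where the iodide reacts before the deactivated bromide, returns to the route at 16.

## Further compounds

F1 | step 11 | 4-bromo-2,6-bis(methoxymethoxy)phenol | COCOc1cc(Br)cc(OCOC)c1O
F2 | step 11 | 5-bromo-2-methoxy-1,3-bis(methoxymethoxy)benzene | COCOc1cc(Br)cc(OCOC)c1OC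
F3 | step 11 | [4-methoxy-3,5-bis(methoxymethoxy)phenyl]boronic acid | COCOc1cc(B(O)O)cc(OCOC)c1OC
F4 | step 11 | 5-bromo-2-[4-methoxy-3,5-bis(methoxymethoxy)phenoxy]-1,3-dimethoxybenzene | COCOc1cc(Oc2c(OC)cc(Br)cc2OC)cc(OCOC)c1OC
F5 | step 11 | BCDEF pentamer with ring F as 4-methoxy-3,5-bis(methoxymethoxy)phenoxy and ring D deoxy | CC(C)[Si](C(C)C)(C(C)C)Oc1cc(OC)c(Oc2cc(OC)c(Oc3cc(OCOC)cc(OCOC)c3Oc3cc(OC)c(Oc4cc(OCOC)c(OC)c(OCOC)c4)c(OC)c3)c(OC)c2)c(OC)c1
F6 | step 11 | BCDEF pentamer with free hydroxyl at C4 of ring D and methoxy at C4 of ring F | CC(C)[Si](C(C)C)(C(C)C)Oc1cc(OC)c(Oc2cc(OC)c(Oc3cc(OCOC)c(O)c(OCOC)c3Oc3cc(OC)c(Oc4cc(OCOC)c(OC)c(OCOC)c4)c(OC)c3)c(OC)c2)c(OC)c1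
F7 | step 10 | {4-[3,5-bis(methoxymethoxy)phenoxy]-3,5-dimethoxyphenyl}boronic acid | COCOc1cc(OCOC)cc(Oc2c(OC)cc(B(O)O)cc2OC)c1
F8 | step 14 | trifluoromethanesulfonate of 22 at C1 of ring B | O=S(=O)(Oc1cc(OC)c(Oc2cc(OC)c(Oc3cc(OCOC)c(OC)c(OCOC)c3Oc3cc(OC)c(Oc4cc(OCOC)c(OC)c(OCOC)c4)c(OC)c3)c(OC)c2)c(OC)c1)C(F)(F)F
F9 | step 15 | pentadecaacetate of 25 | CC(=O)Oc1cc(OC(C)=O)c(Oc2cc(OC(C)=O)c(Oc3cc(OC(C)=O)c(Oc4cc(OC(C)=O)c(OC(C)=O)c(OC(C)=O)c4Oc4cc(OC(C)=O)c(Oc5cc(OC(C)=O)c(OC(C)=O)c(OC(C)=O)c5)c(OC(C)=O)c4)c(OC(C)=O)c3)c(OC(C)=O)c2)c(OC(C)=O)c1
F10 | step 3 | 2-(benzyloxy)-5-bromo-1,3-dimethoxybenzene | COc1cc(Br)cc(OC)c1OCc1ccccc1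
F11 | step 3 | 4-[4-(benzyloxy)-3,5-dimethoxyphenoxy]-3,5-dimethoxybenzaldehyde | O=Cc1cc(OC)c(Oc2cc(OC)c(OCc3ccccc3)c(OC)c2)c(OC)c1
F12 | step 3 | 4-(4-hydroxy-3,5-dimethoxyphenoxy)-3,5-dimethoxybenzaldehyde | O=Cc1cc(OC)c(Oc2cc(OC)c(O)c(OC)c2)c(OC)c1
F13 | step 9 | 1-iodo-3,5-bis(methoxymethoxy)benzene | COCOc1cc(I)cc(OCOC)c1
A1 | alternative 1 | 5-(ABC-oxy)-2,3-dimethoxy-1,4-benzoquinone | COC1=C(OC)C(=O)C(Oc2c(OC)cc(Oc3c(OC)cc(Oc4c(OC)cc(OC)cc4OC)cc3OC)cc2OC)=CC1=O
A2 | alternative 1 | 4-(ABC-oxyethynyl)-4-hydroxy-2,3-dimethoxycyclobut-2-en-1-one | COC1=C(OC)C(O)(C#COc2c(OC)cc(Oc3c(OC)cc(Oc4c(OC)cc(OC)cc4OC)cc3OC)cc2OC)C1=O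
A3 | alternative 1 | dimethyl squarate (3,4-dimethoxycyclobut-3-ene-1,2-dione) | COC1=C(OC)C(=O)C1=O
A4 | alternative 1 | ethynyl ether of the methylated ABC trimer phenol | C#COc1c(OC)cc(Oc2c(OC)cc(Oc3c(OC)cc(OC)cc3OC)cc2OC)cc1OC
A5 | alternative 2 | hexamer with free phloroglucinol ring A and rings B to F methylated | Oc1cc(O)c(Oc2cc(OC)c(Oc3cc(OC)c(Oc4cc(OC)c(OC)c(OC)c4Oc4cc(OC)c(Oc5cc(OC)c(OC)c(OC)c5)c(OC)c4)c(OC)c3)c(OC)c2)c(O)c1
A6 | alternative 2 | methyl 6-(methylated BCDEF pentamer-oxy)-3,5-dioxohexanoate | COC(=O)CC(=O)CC(=O)COc1cc(OC)c(Oc2cc(OC)c(Oc3cc(OC)c(OC)c(OC)c3Oc3cc(OC)c(Oc4cc(OC)c(OC)c(OC)c4)c(OC)c3)c(OC)c2)c(OC)c1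
A7 | alternative 3 | methylated ABCDE pentamer with ring E C4 oxygen as tert-butyldimethylsilyl ether | COc1cc(OC)c(Oc2cc(OC)c(Oc3cc(OC)c(Oc4cc(OC)c(OC)c(OC)c4Oc4cc(OC)c(O[Si](C)(C)C(C)(C)C)c(OC)c4)c(OC)c3)c(OC)c2)c(OC)c1
A8 | alternative 3 | [(methylated ABCD tetramer-oxy)methyl]triphenylphosphonium chloride | COc1cc(OC)c(Oc2cc(OC)c(Oc3cc(OC)c(Oc4cc(OC)c(OC)c(OC)c4OC[P+](c4ccccc4)(c4ccccc4)c4ccccc4)c(OC)c3)c(OC)c2)c(OC)c1.[Cl-]
A9 | alternative 3 | 3,5-dimethoxy-4H-pyran-4-one | COC1=COC=C(OC)C1=O
A10 | alternative 3 | 4-(tert-butyldimethylsilyloxy)-3,5-dimethoxypyrylium trifluoromethanesulfonate | COc1c[o+]cc(OC)c1O[Si](C)(C)C(C)(C)C.[O-]S(=O)(=O)C(F)(F)F
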